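Sideroxylonal B is read as (2R,3S,4S), with ring B and isopropyl cis and isopropyl and isobutyl trans. It equals two 2,4-diformylphloroglucinols plus two isovaleraldehydes minus two H2O. Ring A = fused arene, ring B = pendant arene, ring C = dihydropyran (O1, C2, C3, C4, C4a, C8a).
First cut (key step): C2–C1' between ring C and ring B, together with O1–C2. C2 goes back to the aldehyde carbon of a chroman-2-ol and ring B to free 2,4-diformylphloroglucinol, following the quinone-methide logic of the presumed biogenesis in a polar, catalyst-controlled form.
Enabling feature: C2 is an aldehyde-level carbon held between O1 (the phenoxide of the acidic ring A) and C1' of ring B, whose neighbours C2' and C6' both carry OH. O1–C2 can therefore open and close through the ortho-quinone methide of ring B, and the ring B precursor has only one free ring CH, flanked by two OH.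
Second cut (same flask): C3–C4, from a chiral enamine of isovaleraldehyde and the ortho-quinone methide of ring A, which is released from a racemic sulfone made from diformylphloroglucinol, isovaleraldehyde and sulfinate.
Ring order: rings A and B come ready-made from phloroglucinol by double formylation. Ring C is the only ring formed: it closes provisionally as a lactol, reopens, and closes for good by oxa-Michael addition in the key step.

Key step: step 3

Assumption: of the four diastereomers that share (4S), the target is taken to be the most stable (reasoning in step 3). Enantiomeric purity rests on the first stage of step 3, and a final recrystallisation is foreseen to raise it if needed.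

Step 1
Reactants: 1 phloroglucinol
Product: 2 2,4-diformylphloroglucinol (2,4,6-trihydroxybenzene-1,3-dicarbaldehyde)
Conditions: POCl3 (2.2 equiv), DMF (2.2 equiv), 1,4-dioxane, 0 °C to rt; then ice-water
Reagents that add atoms: N,N-dimethylformamide, CN(C)C=O; water, O
Why: Double Vilsmeier–Haack formylation, in which the chloroiminium salt attacks the very electron-rich ring twice and the two iminium groups deactivate it enough that the third position should stay free with two equivalents of reagent; no stereocentre is formed.

Step 2
Reactants: 2 2,4-diformylphloroglucinol; 3 isovaleraldehyde (3-methylbutanal)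
Product: 4 (±)-2,4,6-trihydroxy-5-[3-methyl-1-(4-methylbenzenesulfonyl)butyl]benzene-1,3-dicarbaldehyde
Conditions: 3 (1.5 equiv), p-TolSO2Na (1.5 equiv), HCO2H/H2O, rt; product filtered off
Reagents that add atoms: sodium p-toluenesulfinate, Cc1ccc(cc1)S(=O)[O-].[Na+]
Why: Three-component sulfonylalkylation (Knoevenagel-type condensation of the only free ring CH with the aldehyde, then conjugate addition of sulfinate sulfur to the resulting ortho-quinone methide), the reaction type used for 2-(1-sulfonylalkyl)phenols, sulfonylalkyl naphthols and sulfonylalkyl indoles; the acidic medium keeps the phenols protonated so that the sulfone should not eliminate, and the new stereocentre is racemic on purpose because step 3 erases it.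

Step 3
Reactants: 4 racemic sulfone; 3 isovaleraldehyde; 2 2,4-diformylphloroglucinol
Product: 8 sideroxylonal B, via ring-A quinone methide 5 (not isolated), via chroman-2-ol 6 (not isolated), via ring-B quinone methide 7 (not isolated)
Conditions: 4 (1.05 equiv), 3 (1.0 equiv), (R)-2-[diphenyl(trimethylsilyloxy)methyl]pyrrolidine (20 mol %), NaOAc (1.1 equiv), H2O (5 equiv), MeCN, −10 °C; then 2 (1.0 equiv), N,N'-dimethylethane-1,2-diamine (20 mol %), 40 °C
Reagents that add atoms: none
Why: Proposed new method: acetate expels sulfinate from 4 (E1cB) to give the flat, achiral 5, the E-enamine formed from 3 and the pyrrolidine catalyst adds to its exocyclic carbon (C3–C4 bond) and hydrolysis with hemiacetal closure gives 6; once 2 is added, the open aldehyde tautomer of 6 condenses through its diamine-derived iminium ion with the one free ring carbon of 2 (Mannich/Knoevenagel event, C2–C1' bond), loss of the amine gives 7, and a phenol oxygen of ring A adds to the exocyclic carbon of 7. The closest known reaction types are the amine-catalysed Michael addition of aldehydes to ortho-quinone methides released from 2-(1-sulfonylalkyl)phenols, the Knoevenagel generation of ortho-quinone methides from 2 and aldehydes, and the Knoevenagel/oxa-Michael C-glycosidation of unprotected lactols with 1,3-dicarbonyl compounds; new are their relay in one flask and a hindered α-branched lactol as the aldehyde partner. Ring C is the only ring closed, first provisionally by 6-exo-trig hemiacetalisation and finally by a reversible 6-exo-trig oxa-Michael addition of O1 to C2, and either ortho oxygen of ring A gives the same constitution because that ring is symmetric about its C4a–C7 axis. C3 is set by the catalyst, whose diphenyl(silyloxy)methyl group blocks one face of the s-trans E-enamine, and C4 by the synclinal, endo-type transition state that holds the quinone methide C=O under the enamine nitrogen and the isobutyl group outside (prototropy between the two ortho oxygens of 5 always makes this geometry available), the same topicity as in the syn-selective Michael addition of aldehydes to nitroalkenes, so that the (R)-catalyst should give (3S,4S), that is 3,4-trans. C2 is set by the substrate under equilibrating conditions: because O1–C2 reopens through 7, the mixture should drain to the epimer with ring B equatorial, isobutyl pseudoaxial (away from the 5-OH) and isopropyl axial and anti to isobutyl (no syn-axial partner at O1 or C4a), which is the 2,3-cis-3,4-trans array (2R,3S,4S), whereas the C2 epimer must either place ring B syn-axial to isobutyl or push isobutyl against the 5-OH. The step needs 5 to meet the enamine and not a phenolic carbon nucleophile, 2 to meet 6 and not free 3, and C3 to survive, which is secured by adding 2 only after 4 is consumed with 3 as the limiting reagent, by the two formyl groups that block all but one ring carbon of 2 (so that 8 has no free ring CH and cannot react on) and are too strongly hydrogen-bonded to condense with secondary amines, and by a pyrrolidine catalyst too bulky to form an enamine from the α-branched product.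

Compound list
1 | phloroglucinol (benzene-1,3,5-triol) | Oc1cc(O)cc(O)c1 | starting material
2 | 2,4-diformylphloroglucinol (2,4,6-trihydroxybenzene-1,3-dicarbaldehyde) | O=Cc1c(O)cc(O)c(C=O)c1O | intermediate
3 | isovaleraldehyde (3-methylbutanal) | CC(C)CC=O | starting material
4 | (±)-2,4,6-trihydroxy-5-[3-methyl-1-(4-methylbenzenesulfonyl)butyl]benzene-1,3-dicarbaldehyde | CC(C)CC(c1c(O)c(C=O)c(O)c(C=O)c1O)S(=O)(=O)c1ccc(C)cc1 | intermediate
5 | ring-A ortho-quinone methide: 2,4-dihydroxy-5-(3-methylbutylidene)-6-oxocyclohexa-1,3-diene-1,3-dicarbaldehyde (alkene geometry mobile through prototropy of the two flanking oxygens) | CC(C)CC=C1C(=O)C(C=O)=C(O)C(C=O)=C1O | intermediate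
6 | (3S,4S)-2,5,7-trihydroxy-4-(2-methylpropyl)-3-(propan-2-yl)-3,4-dihydro-2H-chromene-6,8-dicarbaldehyde (both C2 anomers, in equilibrium with the open hydroxy aldehyde tautomer) | CC(C)C[C@@H]1c2c(O)c(C=O)c(O)c(C=O)c2OC(O)[C@H]1C(C)C | intermediate
7 | ring-B ortho-quinone methide: ring-opened isomer of 8, with the ring A phenol free, the two sp3 centres arranged as in 6, and C2 as the exocyclic methine of a 2,4-dihydroxy-6-oxocyclohexadiene-1,3-dicarbaldehyde | CC(C)C[C@H](c1c(O)c(C=O)c(O)c(C=O)c1O)[C@H](C(C)C)C=C1C(=O)C(C=O)=C(O)C(C=O)=C1O | intermediate
8 | sideroxylonal B, (2R,3S,4S)-2-(3,5-diformyl-2,4,6-trihydroxyphenyl)-5,7-dihydroxy-4-(2-methylpropyl)-3-(propan-2-yl)-3,4-dihydro-2H-chromene-6,8-dicarbaldehyde | CC(C)C[C@@H]1c2c(O)c(C=O)c(O)c(C=O)c2O[C@@H](c2c(O)c(C=O)c(O)c(C=O)c2O)[C@H]1C(C)C | target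

Total step count: 3. Longest linear sequence: 3 (1 to 2 to 4 to 8; compound 2 enters twice).

Steps most likely to fail

Step 3 (Proposed new method). Three processes may interfere:
- The pyrrolidine catalyst may be tied up by conjugate addition to the very electrophilic ring-A quinone methide.
- Attack of the deactivated ring carbon on the hindered α-branched aldehyde may be slow. Enamine-mediated epimerisation at C3 or retro-Michael erosion at C4 could then compete.
- Equilibration at C2 may stay incomplete.

The fallback cuts the relay into known reactions and changes the oxidation level of ring B at the coupling. It sets out from 4 and 3 and comes back at 8. Only the first stage is run (same catalyst and base), and chroman-2-ol 6 is isolated. Compound 6 is then coupled not with 2 but with an excess of the far more nucleophilic phloroglucinol 1 under acid catalysis (Sc(OTf)3, MeCN/H2O, rt to 40 °C). This is a Friedel–Crafts hydroxyalkylation with cyclisation, the reaction type of the direct C-arylation of unprotected lactols with phloroglucinols. It should give (2R,3S,4S)-5,7-dihydroxy-4-(2-methylpropyl)-3-(propan-2-yl)-2-(2,4,6-trihydroxyphenyl)-3,4-dihydro-2H-chromene-6,8-dicarbaldehyde F1, with C2 again under thermodynamic control. Ring A of F1 has no free position, so a Vilsmeier–Haack reaction with excess POCl3/DMF, then water, can only formylate the two free carbons of ring B and should give 8.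

Step 2. The quinone methide may be captured by a second molecule of the phenol (double arylation) instead of by sulfinate, and sulfinate may be lost prematurely during isolation. The fallback sets out from 2 and 3 and comes back at 4. A Mannich (Betti) condensation with excess morpholine (EtOH, rt) should give the zwitterionic 2,4,6-trihydroxy-5-[3-methyl-1-(morpholin-4-yl)butyl]benzene-1,3-dicarbaldehyde F2. The amine traps the quinone methide faster than any carbon nucleophile, and the salt-like product precipitates. The amine of F2 is then exchanged for sulfinate by elimination–addition (p-TolSO2Na, aqueous HCO2H, rt), the known substitution of phenolic Mannich bases. The amine stays in the acidic aqueous phase and 4 is filtered off.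

Step 1. The degree of formylation may be imprecise (under- and over-formylation), and the polar polyphenols are hard to separate. The fallback sets out from 1 and comes back at 2.
- O-methylation (Me2SO4, K2CO3, acetone, reflux) gives 1,3,5-trimethoxybenzene F3.
- Rieche formylation (Cl2CHOMe, TiCl4, CH2Cl2, 0 °C) should stop at 2,4,6-trimethoxybenzene-1,3-dicarbaldehyde F4, because the ring is then strongly deactivated and the neutral products can be chromatographed.
- BBr3 (CH2Cl2, −78 °C to rt) cleaves the three methyl ethers, each of which is ortho to a chelating formyl group, to give 2.

Further compounds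
F1 | step 3 | (2R,3S,4S)-5,7-dihydroxy-4-(2-methylpropyl)-3-(propan-2-yl)-2-(2,4,6-trihydroxyphenyl)-3,4-dihydro-2H-chromene-6,8-dicarbaldehyde | CC(C)C[C@@H]1c2c(O)c(C=O)c(O)c(C=O)c2O[C@@H](c2c(O)cc(O)cc2O)[C@H]1C(C)C
F2 | step 2 | (±)-2,4,6-trihydroxy-5-[3-methyl-1-(morpholin-4-yl)butyl]benzene-1,3-dicarbaldehyde | CC(C)CC(N1CCOCC1)c1c(O)c(C=O)c(O)c(C=O)c1O
F3 | step 1 | 1,3,5-trimethoxybenzene | COc1cc(OC)cc(OC)c1
F4 | step 1 | 2,4,6-trimethoxybenzene-1,3-dicarbaldehyde | COc1cc(OC)c(C=O)c(OC)c1C=O
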